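**Retrosynthetic overview**

- Hansforester J is a linear tetraester A–B–C–D. The last skeletal disconnection is the hindered benzoate bond between the carboxyl carbon of ring C and the oxygen of butanoate unit B, which gives an A–B alcohol and a C–D acid.
- Both halves come from one ester of (R)-1-[3,5-bis(benzyloxy)phenyl]propan-2-ol with silyl-protected (R)-3-hydroxybutanoic acid. Desilylation gives the alcohol; formylation and oxidation at the ring carbon between the side chain and one benzyloxy group give the acid.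
- The strategy rests on the 5-alkylresorcinol pattern shared by rings A and C: oxygen on C1 and C3, the (R)-2-oxypropyl chain on C5, hydrogen on C2, C4 and C6. This benzene ring is assembled in one thermal operation from a 3-substituted cyclobutenone and triisopropylsilyloxyacetylene (Danheiser benzannulation).
- Ring order: first the four-membered ring of the cyclobutenone (dichloroketene (2+2) addition to silylated (R)-pent-4-yn-2-ol, then dechlorination), then the benzene ring; no other ring is formed. The silyloxyacetylene comes from 3-phenylisoxazole by ynolate fragmentation and O-silylation.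

Key step: step 5

Remark: read from the SMILES, all four stereocentres are (R). The two carbinol centres of rings A and C come from (R)-pent-4-yn-2-ol and the two butanoate centres from ethyl (R)-3-hydroxybutanoate.

**Route**

Step 1
Reactants: 1 (R)-pent-4-yn-2-ol
Product: 2 (R)-tert-butyldimethyl(pent-4-yn-2-yloxy)silane
Conditions: TBSCl, imidazole, DMF, 0 °C to rt
Reagents that add atoms: tert-butyldimethylsilyl chloride, CC(C)(C)[Si](C)(C)Cl
Why: Imidazole-mediated silyl ether formation masks the secondary alcohol against acylation by dichloroketene and does not touch the (R) centre.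

Step 2
Reactants: 2 (R)-tert-butyldimethyl(pent-4-yn-2-yloxy)silane; 3 trichloroacetyl chloride
Product: 5 4,4-dichloro-3-[(R)-2-(tert-butyldimethylsilyloxy)propyl]cyclobut-2-en-1-one, via dichloroketene 4 (not isolated)
Conditions: Zn–Cu couple, Et2O/DME, rt, slow addition of 3
Reagents that add atoms: none
Why: Ketene–alkyne (2+2) cycloaddition, in which dichloroketene made by zinc dechlorination of 3 adds to the terminal alkyne with the unsubstituted alkyne carbon bonding to the ketene carbonyl carbon, should give the 3-substituted 4,4-dichlorocyclobutenone as it does with other 1-alkynes.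

Step 3
Reactants: 5 4,4-dichloro-3-[(R)-2-(tert-butyldimethylsilyloxy)propyl]cyclobut-2-en-1-one
Product: 6 (R)-3-[2-(tert-butyldimethylsilyloxy)propyl]cyclobut-2-en-1-one
Conditions: Zn dust, AcOH, TMEDA, EtOH, 0 °C to rt
Reagents that add atoms: none
Why: Reductive dechlorination of the α,α-dichloroketone by zinc in buffered acetic acid is the standard way to 3-alkylcyclobutenones and is mild enough for the silyl ether and the strained enone.

Step 4
Reactants: 7 3-phenylisoxazole
Product: 9 triisopropylsilyloxyacetylene, via lithium ethynolate 8 (not isolated)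
Conditions: n-BuLi, THF, −78 to −20 °C; TIPSOTf, −78 to 0 °C; short silica plug in pentane, used at once
Reagents that add atoms: triisopropylsilyl trifluoromethanesulfonate, CC(C)[Si](OS(=O)(=O)C(F)(F)F)(C(C)C)C(C)C
Why: Lithiation of a 5-unsubstituted isoxazole at C5 triggers anionic cycloreversion to benzonitrile and the lithium ynolate, and the hard, bulky silyl triflate should silylate the ynolate on oxygen as in the known preparations of triisopropylsilyl ynol ethers from ynolates.

Step 5
Reactants: 6 (R)-3-[2-(tert-butyldimethylsilyloxy)propyl]cyclobut-2-en-1-one; 9 triisopropylsilyloxyacetylene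
Product: 14 (R)-3-[2-(tert-butyldimethylsilyloxy)propyl]-5-(triisopropylsilyloxy)phenol, via vinylketene 10 (not isolated), via 4-vinylcyclobutenone 11 (not isolated), via dienylketene 12 (not isolated), via cyclohexadienone 13 (not isolated)
Conditions: 9 (2 equiv), toluene, 80 °C then 110 °C, sealed tube, argon
Reagents that add atoms: none
Why: Danheiser benzannulation: conrotatory 4π opening of 6 gives vinylketene 10, whose ketene C=C bond takes up ynol ether 9 in a (2+2) cycloaddition, the nucleophilic CH terminus of 9 bonding to the ketene carbonyl carbon (future C1–C2) and the oxygen-bearing carbon to the ketene α-carbon (future C3–C4), to give 4-vinylcyclobutenone 11. A second 4π opening gives dienylketene 12 (reversibly, so the geometry able to cyclise is drained off), and ring A is closed by 6π electrocyclisation between the ketene carbon and the methylidene carbon (C1–C6) to dienone 13, which tautomerises to phenol 14. The closest known reactions are the thermal benzannulations of 3-alkylcyclobutenones with 1-silyloxy- and 1-alkoxyalkynes, which give 5-alkylresorcinol monoethers. No lasting stereocentre is formed (the sp3 ring carbon of 11 is lost on opening) and the remote (R) silyl ether is inert under the neutral thermal conditions. The step needs regioselectivity in the (2+2) addition, and the polarisation of the ynol ether secures it, so that the ketene oxygen becomes the C1 hydroxyl, the silyloxy group sits on C3 and the side chain on C5; the excess of 9 keeps capture of 10 ahead of its dimerisation.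

Step 6
Reactants: 14 (R)-3-[2-(tert-butyldimethylsilyloxy)propyl]-5-(triisopropylsilyloxy)phenol
Product: 15 (R)-5-(2-hydroxypropyl)benzene-1,3-diol
Conditions: TBAF (3 equiv), THF, 0 °C to rt; aqueous work-up
Reagents that add atoms: none
Why: Fluoride-induced Si–O cleavage should remove both the aryl triisopropylsilyl and the secondary tert-butyldimethylsilyl ether without touching the stereocentre.

Step 7
Reactants: 15 (R)-5-(2-hydroxypropyl)benzene-1,3-diol
Product: 16 (R)-1-[3,5-bis(benzyloxy)phenyl]propan-2-ol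
Conditions: BnBr (2.2 equiv), K2CO3, acetone, reflux
Reagents that add atoms: benzyl bromide, BrCc1ccccc1
Why: Williamson ether synthesis under weak-base conditions deprotonates only the two phenols, so both are benzylated while the secondary alcohol stays free.

Step 8
Reactants: 17 ethyl (R)-3-hydroxybutanoate
Product: 18 ethyl (R)-3-(tert-butyldiphenylsilyloxy)butanoate
Conditions: TBDPSCl, imidazole, DMF, rt
Reagents that add atoms: tert-butyldiphenylsilyl chloride, CC(C)(C)[Si](Cl)(c1ccccc1)c1ccccc1
Why: Imidazole-mediated silylation gives an acid-robust silyl ether that should survive saponification, carbodiimide coupling and the later Vilsmeier–Haack conditions.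

Step 9
Reactants: 18 ethyl (R)-3-(tert-butyldiphenylsilyloxy)butanoate
Product: 19 (R)-3-(tert-butyldiphenylsilyloxy)butanoic acid
Conditions: LiOH·H2O, THF/MeOH/H2O, rt; then 1 M HCl
Reagents that add atoms: lithium hydroxide, [Li+].[OH-]
Why: Ester saponification at room temperature should proceed without β-elimination of the silyloxy group, and the stereocentre is not α to the carbonyl and cannot epimerise.

Step 10
Reactants: 16 (R)-1-[3,5-bis(benzyloxy)phenyl]propan-2-ol; 19 (R)-3-(tert-butyldiphenylsilyloxy)butanoic acid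
Product: 20 (R)-1-[3,5-bis(benzyloxy)phenyl]propan-2-yl (R)-3-(tert-butyldiphenylsilyloxy)butanoate
Conditions: EDC·HCl, DMAP, CH2Cl2, 0 °C to rt
Reagents that add atoms: none
Why: Steglich esterification of an unhindered aliphatic acid with a secondary alcohol breaks no bond at either stereocentre, so both (R) centres are carried over. Ester 20 is divided between steps 11 and 12.

Step 11
Reactants: 20 (R)-1-[3,5-bis(benzyloxy)phenyl]propan-2-yl (R)-3-(tert-butyldiphenylsilyloxy)butanoate
Product: 21 (R)-1-[3,5-bis(benzyloxy)phenyl]propan-2-yl (R)-3-hydroxybutanoate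
Conditions: TBAF, AcOH (1:1), THF, rt
Reagents that add atoms: none
Why: Fluoride desilylation buffered with acetic acid should free the β-hydroxy ester without base-induced elimination or retro-aldol cleavage.

Step 12
Reactants: 20 (R)-1-[3,5-bis(benzyloxy)phenyl]propan-2-yl (R)-3-(tert-butyldiphenylsilyloxy)butanoate
Product: 23 (R)-1-[3,5-bis(benzyloxy)-2-formylphenyl]propan-2-yl (R)-3-(tert-butyldiphenylsilyloxy)butanoate, via aryl iminium chloride 22 (not isolated)
Conditions: POCl3, DMF, 0 °C to rt; ice, aq NaOAc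
Reagents that add atoms: N,N-dimethylformamide, CN(C)C=O; water, O
Why: Vilsmeier–Haack formylation of the dialkoxyarene should occur at the ring carbon flanked by the side chain and one benzyloxy group (para to the other), not at the more crowded carbon between the two oxygens, as with 3,5-dialkoxyphenylacetic esters, and the ester and the tert-butyldiphenylsilyl ether tolerate the reagent.

Step 13
Reactants: 23 (R)-1-[3,5-bis(benzyloxy)-2-formylphenyl]propan-2-yl (R)-3-(tert-butyldiphenylsilyloxy)butanoate
Product: 24 2,4-bis(benzyloxy)-6-[(R)-2-{[(R)-3-(tert-butyldiphenylsilyloxy)butanoyl]oxy}propyl]benzoic acid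
Conditions: NaClO2, NaH2PO4, 2-methyl-2-butene, t-BuOH/THF/H2O, rt
Reagents that add atoms: sodium chlorite, [Na+].[O-]Cl=O
Why: Pinnick oxidation converts the aryl aldehyde into the acid, and the alkene scavenger intercepts hypochlorous acid before it can chlorinate the electron-rich ring.

Step 14
Reactants: 24 2,4-bis(benzyloxy)-6-[(R)-2-{[(R)-3-(tert-butyldiphenylsilyloxy)butanoyl]oxy}propyl]benzoic acid; 21 (R)-1-[3,5-bis(benzyloxy)phenyl]propan-2-yl (R)-3-hydroxybutanoate
Product: 26 (R)-4-{[(R)-1-(3,5-bis(benzyloxy)phenyl)propan-2-yl]oxy}-4-oxobutan-2-yl 2,4-bis(benzyloxy)-6-[(R)-2-{[(R)-3-(tert-butyldiphenylsilyloxy)butanoyl]oxy}propyl]benzoate, via acid chloride 25 (not isolated)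
Conditions: (COCl)2, cat. DMF, CH2Cl2, 0 °C to rt, evaporate; then 21, Et3N, DMAP (1 equiv), CH2Cl2, rt to 40 °C
Reagents that add atoms: none
Why: Acyl chloride formation followed by DMAP-catalysed acyl transfer to the secondary alcohol forms the ester at oxygen, so the (R) centre of unit B is retained, and the already acylated side-chain oxygen of 25 blocks lactonisation to a dihydroisocoumarin.

Step 15
Reactants: 26 (the fully protected tetraester of step 14)
Product: 27 (R)-4-{[(R)-1-(3,5-bis(benzyloxy)phenyl)propan-2-yl]oxy}-4-oxobutan-2-yl 2,4-bis(benzyloxy)-6-[(R)-2-{[(R)-3-hydroxybutanoyl]oxy}propyl]benzoate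
Conditions: HF·pyridine, pyridine, THF, 0 °C to rt
Reagents that add atoms: none
Why: Acidic fluoride cleavage of the silyl ether avoids any basic species, so the β-aroyloxy ester of unit B should not undergo E1cB elimination.

Step 16
Reactants: 27 (the tetrabenzyl ether of step 15)
Product: 28 Hansforester J
Conditions: H2 (1 atm), 10% Pd/C, EtOAc/EtOH, rt
Reagents that add atoms: none
Why: Hydrogenolysis of the four aryl benzyl ethers over Pd/C leaves the alkyl and aryl esters and all four (R) stereocentres untouched and should deliver the target after filtration.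

**Compound list**

1 | (R)-pent-4-yn-2-ol | C[C@@H](O)CC#C | starting material
2 | (R)-tert-butyldimethyl(pent-4-yn-2-yloxy)silane | C#CC[C@@H](C)O[Si](C)(C)C(C)(C)C | intermediate
3 | trichloroacetyl chloride | ClC(=O)C(Cl)(Cl)Cl | starting material
4 | dichloroketene | O=C=C(Cl)Cl | intermediate (not isolated)
5 | 4,4-dichloro-3-[(R)-2-(tert-butyldimethylsilyloxy)propyl]cyclobut-2-en-1-one | O=C1C=C(C[C@@H](C)O[Si](C)(C)C(C)(C)C)C1(Cl)Cl | intermediate
6 | (R)-3-[2-(tert-butyldimethylsilyloxy)propyl]cyclobut-2-en-1-one | O=C1C=C(C[C@@H](C)O[Si](C)(C)C(C)(C)C)C1 | intermediate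
7 | 3-phenylisoxazole | c1ccc(-c2ccon2)cc1 | starting material
8 | lithium ethynolate | [Li+].[O-]C#C | intermediate (not isolated)
9 | triisopropylsilyloxyacetylene, (ethynyloxy)triisopropylsilane | C#CO[Si](C(C)C)(C(C)C)C(C)C | intermediate
10 | (R)-5-(tert-butyldimethylsilyloxy)-3-methylidenehex-1-en-1-one (vinylketene) | O=C=CC(=C)C[C@@H](C)O[Si](C)(C)C(C)(C)C | intermediate (not isolated)
11 | 4-[(R)-4-(tert-butyldimethylsilyloxy)pent-1-en-2-yl]-3-(triisopropylsilyloxy)cyclobut-2-en-1-one, both C4 epimers | O=C1C=C(O[Si](C(C)C)(C(C)C)C(C)C)C1C(=C)C[C@@H](C)O[Si](C)(C)C(C)(C)C | intermediate (not isolated)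
12 | (3E,7R)-7-(tert-butyldimethylsilyloxy)-5-methylidene-3-(triisopropylsilyloxy)octa-1,3-dien-1-one (dienylketene, ketene arm and propenyl unit cis) | O=C=C/C(O[Si](C(C)C)(C(C)C)C(C)C)=C\C(=C)C[C@@H](C)O[Si](C)(C)C(C)(C)C | intermediate (not isolated)
13 | 5-[(R)-2-(tert-butyldimethylsilyloxy)propyl]-3-(triisopropylsilyloxy)cyclohexa-2,4-dien-1-one | O=C1C=C(O[Si](C(C)C)(C(C)C)C(C)C)C=C(C[C@@H](C)O[Si](C)(C)C(C)(C)C)C1 | intermediate (not isolated)
14 | (R)-3-[2-(tert-butyldimethylsilyloxy)propyl]-5-(triisopropylsilyloxy)phenol | C[C@H](Cc1cc(O)cc(O[Si](C(C)C)(C(C)C)C(C)C)c1)O[Si](C)(C)C(C)(C)C | intermediate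
15 | (R)-5-(2-hydroxypropyl)benzene-1,3-diol | C[C@@H](O)Cc1cc(O)cc(O)c1 | intermediate
16 | (R)-1-[3,5-bis(benzyloxy)phenyl]propan-2-ol | C[C@@H](O)Cc1cc(OCc2ccccc2)cc(OCc2ccccc2)c1 | intermediate
17 | ethyl (R)-3-hydroxybutanoate | CCOC(=O)C[C@@H](C)O | starting material
18 | ethyl (R)-3-(tert-butyldiphenylsilyloxy)butanoate | CCOC(=O)C[C@@H](C)O[Si](c1ccccc1)(c1ccccc1)C(C)(C)C | intermediate
19 | (R)-3-(tert-butyldiphenylsilyloxy)butanoic acid | OC(=O)C[C@@H](C)O[Si](c1ccccc1)(c1ccccc1)C(C)(C)C | intermediate
20 | (R)-1-[3,5-bis(benzyloxy)phenyl]propan-2-yl (R)-3-(tert-butyldiphenylsilyloxy)butanoate | C[C@H](Cc1cc(OCc2ccccc2)cc(OCc2ccccc2)c1)OC(=O)C[C@@H](C)O[Si](c1ccccc1)(c1ccccc1)C(C)(C)C | intermediate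
21 | (R)-1-[3,5-bis(benzyloxy)phenyl]propan-2-yl (R)-3-hydroxybutanoate | C[C@H](Cc1cc(OCc2ccccc2)cc(OCc2ccccc2)c1)OC(=O)C[C@@H](C)O | intermediate
22 | N-{2,4-bis(benzyloxy)-6-[(R)-2-{[(R)-3-(tert-butyldiphenylsilyloxy)butanoyl]oxy}propyl]benzylidene}-N-methylmethanaminium chloride | C[N+](C)=Cc1c(OCc2ccccc2)cc(OCc2ccccc2)cc1C[C@@H](C)OC(=O)C[C@@H](C)O[Si](c1ccccc1)(c1ccccc1)C(C)(C)C.[Cl-] | intermediate (not isolated)
23 | (R)-1-[3,5-bis(benzyloxy)-2-formylphenyl]propan-2-yl (R)-3-(tert-butyldiphenylsilyloxy)butanoate | O=Cc1c(OCc2ccccc2)cc(OCc2ccccc2)cc1C[C@@H](C)OC(=O)C[C@@H](C)O[Si](c1ccccc1)(c1ccccc1)C(C)(C)C | intermediate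
24 | 2,4-bis(benzyloxy)-6-[(R)-2-{[(R)-3-(tert-butyldiphenylsilyloxy)butanoyl]oxy}propyl]benzoic acid | OC(=O)c1c(OCc2ccccc2)cc(OCc2ccccc2)cc1C[C@@H](C)OC(=O)C[C@@H](C)O[Si](c1ccccc1)(c1ccccc1)C(C)(C)C | intermediate
25 | 2,4-bis(benzyloxy)-6-[(R)-2-{[(R)-3-(tert-butyldiphenylsilyloxy)butanoyl]oxy}propyl]benzoyl chloride | ClC(=O)c1c(OCc2ccccc2)cc(OCc2ccccc2)cc1C[C@@H](C)OC(=O)C[C@@H](C)O[Si](c1ccccc1)(c1ccccc1)C(C)(C)C | intermediate (not isolated)
26 | (R)-4-{[(R)-1-(3,5-bis(benzyloxy)phenyl)propan-2-yl]oxy}-4-oxobutan-2-yl 2,4-bis(benzyloxy)-6-[(R)-2-{[(R)-3-(tert-butyldiphenylsilyloxy)butanoyl]oxy}propyl]benzoate | C[C@H](Cc1cc(OCc2ccccc2)cc(OCc2ccccc2)c1)OC(=O)C[C@@H](C)OC(=O)c1c(OCc2ccccc2)cc(OCc2ccccc2)cc1C[C@@H](C)OC(=O)C[C@@H](C)O[Si](c1ccccc1)(c1ccccc1)C(C)(C)C | intermediate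
27 | (R)-4-{[(R)-1-(3,5-bis(benzyloxy)phenyl)propan-2-yl]oxy}-4-oxobutan-2-yl 2,4-bis(benzyloxy)-6-[(R)-2-{[(R)-3-hydroxybutanoyl]oxy}propyl]benzoate | C[C@H](Cc1cc(OCc2ccccc2)cc(OCc2ccccc2)c1)OC(=O)C[C@@H](C)OC(=O)c1c(OCc2ccccc2)cc(OCc2ccccc2)cc1C[C@@H](C)OC(=O)C[C@@H](C)O | intermediate
28 | Hansforester J | C[C@H](Cc1cc(O)cc(O)c1)OC(=O)C[C@@H](C)OC(=O)c1c(O)cc(O)cc1C[C@@H](C)OC(=O)C[C@@H](C)O | target

**Step count**

Total: 16 steps. Longest linear sequence: 12 steps (steps 1, 2, 3, 5, 6, 7, 10, 12, 13, 14, 15, 16).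

**Steps most likely to fail**

1. Step 5 (benzannulation). The bimolecular capture of vinylketene 10 by the terminal ynol ether may lose to dimerisation of the vinylketene. The ynol ether may also decay thermally by silyl shift or polymerisation, and the phenol formed may be O-acylated by vinylketene. The fallback sets out from acid 19 and returns at alcohol 16; it buys the resorcinol ring instead of building it. Acid 19 is condensed with N-hydroxyphthalimide (N,N'-diisopropylcarbodiimide, cat. DMAP, CH2Cl2) to the redox-active ester 1,3-dioxoisoindolin-2-yl (R)-3-(tert-butyldiphenylsilyloxy)butanoate F1. Purchased 1-bromo-3,5-bis(benzyloxy)benzene is converted by bromine–lithium exchange (n-BuLi, THF, −78 °C) into [3,5-bis(benzyloxy)phenyl]lithium F2 and transmetalated with ZnCl2 to [3,5-bis(benzyloxy)phenyl]zinc chloride F3. Nickel-catalysed decarboxylative arylation (NiCl2·glyme, 4,4'-di-tert-butyl-2,2'-bipyridine, THF/DMF, rt) joins F1 and F3 to (R)-{[1-(3,5-bis(benzyloxy)phenyl)propan-2-yl]oxy}(tert-butyl)diphenylsilane F4. The radical is primary and the stereocentre next to it is not involved, so (R) is kept. TBAF in THF then gives 16.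

2. Step 4 (silyloxyacetylene). The unhindered carbon terminus of ynolate 8 may be silylated instead of oxygen, giving a silylketene, and butyllithium may add to the C=N bond in competition with C5 lithiation. The fallback replaces 7 by purchased ethynyltrimethylsilane (9 is the first compound of its branch, so no numbered compound precedes it) and returns at 9. Deprotonation (n-BuLi, THF, −78 °C) gives lithium (trimethylsilyl)acetylide F5. Oxidation with lithium tert-butyl peroxide (from tert-butyl hydroperoxide and LiN(SiMe3)2, −78 to 0 °C) gives lithium 2-(trimethylsilyl)ethynolate F6, whose carbon terminus is blocked. O-Silylation with triisopropylsilyl trifluoromethanesulfonate gives triisopropyl{[(trimethylsilyl)ethynyl]oxy}silane F7. The alkynyl C–Si bond is then cleaved with K2CO3 in MeOH at −20 °C under close monitoring, so that the bulkier O–Si bond is kept, to give 9.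

3. Step 14 (hindered esterification). Acyl transfer from the doubly ortho-substituted, electron-rich acyl chloride to a secondary β-hydroxy ester may be slow. This would leave time for intramolecular attack of the side-chain ester on the acyl chloride (lactonisation) or for elimination in the β-acyloxy ester. The fallback sets out from alcohol 16 (with acid 24 unchanged) and returns at 26; the bond is made by substitution at the carbinol carbon instead of at the acyl carbon. Purchased ethyl (S)-3-hydroxybutanoate is silylated (TBDPSCl, imidazole, DMF) to ethyl (S)-3-(tert-butyldiphenylsilyloxy)butanoate F8 and saponified (LiOH, then HCl) to (S)-3-(tert-butyldiphenylsilyloxy)butanoic acid F9. Steglich esterification with 16 (EDC·HCl, DMAP) gives (R)-1-[3,5-bis(benzyloxy)phenyl]propan-2-yl (S)-3-(tert-butyldiphenylsilyloxy)butanoate F10. Buffered desilylation (TBAF, AcOH) gives (R)-1-[3,5-bis(benzyloxy)phenyl]propan-2-yl (S)-3-hydroxybutanoate F11. Mitsunobu reaction of F11 with acid 24 (PPh3, diisopropyl azodicarboxylate, toluene, 0 °C to rt) lets the hindered carboxylate act as nucleophile and inverts the carbinol centre from (S) to (R), giving 26.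

**Further compounds**

F1 | step 5 | 1,3-dioxoisoindolin-2-yl (R)-3-(tert-butyldiphenylsilyloxy)butanoate | O=C(C[C@@H](C)O[Si](c1ccccc1)(c1ccccc1)C(C)(C)C)ON1C(=O)c2ccccc2C1=O
F2 | step 5 | [3,5-bis(benzyloxy)phenyl]lithium | [Li]c1cc(OCc2ccccc2)cc(OCc2ccccc2)c1
F3 | step 5 | [3,5-bis(benzyloxy)phenyl]zinc chloride | Cl[Zn]c1cc(OCc2ccccc2)cc(OCc2ccccc2)c1
F4 | step 5 | (R)-{[1-(3,5-bis(benzyloxy)phenyl)propan-2-yl]oxy}(tert-butyl)diphenylsilane | C[C@H](Cc1cc(OCc2ccccc2)cc(OCc2ccccc2)c1)O[Si](c1ccccc1)(c1ccccc1)C(C)(C)C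
F5 | step 4 | lithium (trimethylsilyl)acetylide | [Li]C#C[Si](C)(C)C
F6 | step 4 | lithium 2-(trimethylsilyl)ethynolate | [Li+].[O-]C#C[Si](C)(C)C
F7 | step 4 | triisopropyl{[(trimethylsilyl)ethynyl]oxy}silane | C[Si](C)(C)C#CO[Si](C(C)C)(C(C)C)C(C)C
F8 | step 14 | ethyl (S)-3-(tert-butyldiphenylsilyloxy)butanoate | CCOC(=O)C[C@H](C)O[Si](c1ccccc1)(c1ccccc1)C(C)(C)C
F9 | step 14 | (S)-3-(tert-butyldiphenylsilyloxy)butanoic acid | OC(=O)C[C@H](C)O[Si](c1ccccc1)(c1ccccc1)C(C)(C)C
F10 | step 14 | (R)-1-[3,5-bis(benzyloxy)phenyl]propan-2-yl (S)-3-(tert-butyldiphenylsilyloxy)butanoate | C[C@H](Cc1cc(OCc2ccccc2)cc(OCc2ccccc2)c1)OC(=O)C[C@H](C)O[Si](c1ccccc1)(c1ccccc1)C(C)(C)C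
F11 | step 14 | (R)-1-[3,5-bis(benzyloxy)phenyl]propan-2-yl (S)-3-hydroxybutanoate | C[C@H](Cc1cc(OCc2ccccc2)cc(OCc2ccccc2)c1)OC(=O)C[C@H](C)O
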